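The flask has the precatalyst of the autumn run but less starting material than that run, 0.658 of its charge, with the same protic impurity.

all flasks: protic impurity 12.5 mM

|  | starting material | precatalyst | remark | time |
|---|---|---|---|---|
| dawn | 25 mM | 1.8 µM | run made earlier |  |
| spring | 25 mM | 2.9 µM | run made earlier |  |
| autumn | 38 mM | 1.3 µM | run made earlier |  |
| flask | 25 mM | 1.3 µM |  | 2.5 d |

| run | time / h | product / % | starting material / % |
|---|---|---|---|
| dawn | 2.50 | 14 | 86 |
| dawn | 8.00 | 48 | 42 |
| dawn | 12.0 | 65 | 25 |
| dawn | 20.0 | 77 | 8 |
| dawn | 30.0 | 83 | 0 |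
| dawn | 40.0 | 85 | 0 |
| spring | 3.00 | 13 | 79 |
| spring | 5.00 | 37 | 57 |
| spring | 8.00 | 60 | 29 |
| spring | 12.0 | 77 | 14 |
| spring | 20.0 | 84 | 5 |
| spring | 40.0 | 87 | 0 |
| autumn | 3.00 | 7 | 86 |
| autumn | 10.0 | 51 | 41 |
| autumn | 15.0 | 69 | 21 |
| autumn | 25.0 | 77 | 9 |
| autumn | 40.0 | 78 | 5 |

(scatter of a reading: 2 percentage points)



* amount of product in percent of the starting material charged, at 6.0 h, 20 h, 40 h and 2.5 d

The last autumn reading, at 40.0 h, leaves 17.0% of the charge as neither product nor starting material; I call this the lost share, and it carries the scatter of its two readings. I take it from the autumn run, which has the flask's precatalyst, and so I expect the flask's product to end near 83.0%, a reckoning of the end alone.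

The forecast gives 29%, 75%, 81% and 83%, on the ground that “the flask should track autumn closely”.

The flask gives 24.1%, 72.1%, 80.1% and 81.2%, so the forecast is right within the tolerance.

    starting material + protic impurity → quenched substrate (k = 1.60 M⁻¹ h⁻¹)
    starting material + enzyme → product + enzyme, rate k2*[starting material]^1.5*[enzyme]/(1 + ([starting material]/Kh2)^1.5) (36.0 mM, k = 9.40 × 10⁶ M⁻¹·⁵ h⁻¹)
    precatalyst → enzyme (k = 0.0160 h⁻¹)
    enzyme → spent catalyst (k = 0.0670 h⁻¹)

In the flask, the quenching of starting material by protic impurity has half its turnover behind it at 0.235 d, earlier than the enzyme step at 0.370 d, and 95% of it by 1.25 d, when starting material stands at 4.77% and product at 78.3%. From then until 2.50 d both steps in the flask go on, for starting material falls to 1.01% while product rises to 81.2% and quenched substrate from 17.0% to 17.8%, and the flask's lost share at that time is 17.8%, beside the 17.0% read from the autumn run. The spring run, with more precatalyst, shows a lost share of 13.0% at 40.0 h, less than the flask's.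

The runs stem from a simulated flask for an exercise, and the scatter is random.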